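**Plan**
1. Retrosynthesis: after loss of three protecting groups, the dihydrofuran is cut at C3a–C3, C3–C2 and C2–O1 (furo[3,2-c]pyran-4-one numbering). This gives a 4-hydroxy-6-styryl-2-pyranone, a 4-alkoxy-2-pyranone-6-carbaldehyde and a benzylic sulfonium ylide; the styryl C=C is cut to an aldol pair.
2. Enabling feature: C3 and C2 are sp3 one-carbon units. C3 lies between C3a of a 4-hydroxy-2-pyranone and C6 of the second pyranone (ring A), so it is a pyrone aldehyde carbon; C2 lies between C3, O1 and the catechol ring, so it is a benzylic ylide carbon.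
3. Forward: both pyranone rings come from triacetic acid lactone, one extended at its methyl group to the styrylpyranone, the other oxidised there to the aldehyde. The dihydrofuran, the only ring made, closes last in a one-pot Knoevenagel condensation, ylide addition and O-alkylation.
4. Stereochemistry: C2 from the C2-symmetric (2S,5S)-2,5-dimethylthiolane on the ylide (from (2R,5R)-hexane-2,5-diol by double inversion), C3 from the trans-selective closure, the E-alkene from elimination to the conjugated styrene.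
5. Protecting groups: catechols as acetonides; the ring A hydroxyl as 2-(trimethylsilyl)ethyl ether, which fluoride removes beside the acetonides and acid removes together with them.

Key step: step 10

Assumption: the ylide of the thiolanium salt is taken to react through the same face as in the aldehyde epoxidations of this sulfide class, which on that model gives 2S from the (2S,5S)-sulfide; if the opposite sense were found, the salt from (2S,5S)-hexane-2,5-diol would be used with nothing else changed.

**Step 1**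
Reactants: 1 3,4-dihydroxybenzaldehyde
Product: 2 2,2-dimethyl-1,3-benzodioxole-5-carbaldehyde
Conditions: Me2C(OMe)2, TsOH·H2O (cat.), toluene, reflux, MeOH removed over 4 Å MS
Reagents that add atoms: 2,2-dimethoxypropane, COC(C)(C)OC
Why: Acid-catalysed transketalisation closes the isopropylidene ketal on the catechol (acetonide protection), driven by removal of methanol, and the aldehyde is unchanged after aqueous work-up.

**Step 2**
Reactants: 3 4-hydroxy-6-methyl-2H-pyran-2-one (triacetic acid lactone)
Product: 4 6-methyl-4-[2-(trimethylsilyl)ethoxy]-2H-pyran-2-one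
Conditions: Me3SiCH2CH2OH, PPh3, DIAD, THF, 0 °C → rt
Reagents that add atoms: 2-(trimethylsilyl)ethanol, C[Si](C)(C)CCO
Why: Mitsunobu O-alkylation of the acidic vinylogous acid (pKa about 5) goes at the 4-oxygen, as known for this lactone with primary alcohols, and the vinylogous silylethyl ester formed tolerates base but falls to fluoride or strong acid.

**Step 3**
Reactants: 4 6-methyl-4-[2-(trimethylsilyl)ethoxy]-2H-pyran-2-one, 2 2,2-dimethyl-1,3-benzodioxole-5-carbaldehyde
Product: 8 (E)-6-[2-(2,2-dimethyl-1,3-benzodioxol-5-yl)ethenyl]-4-[2-(trimethylsilyl)ethoxy]-2H-pyran-2-one, via lithium dienolate 5 (not isolated), via lithium aldolate 6 (not isolated), via benzylic mesylate 7 (not isolated)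
Conditions: LiN(iPr)2 (1.05 equiv), THF, −78 °C; 2, −78 °C; MsCl (2.2 equiv) then Et3N (3 equiv), −78 °C → rt
Reagents that add atoms: none
Why: Deprotonation of the 6-methyl group gives the extended lithium enolate, which adds to the aldehyde (vinylogous aldol addition, known for 4-alkoxy-6-methyl-2-pyranones), and the mesylate of the electron-rich benzylic alkoxide eliminates with Et3N (E1cB) to the conjugated E-alkene.

**Step 4**
Reactants: 8 (E)-6-[2-(2,2-dimethyl-1,3-benzodioxol-5-yl)ethenyl]-4-[2-(trimethylsilyl)ethoxy]-2H-pyran-2-one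
Product: 9 (E)-6-[2-(2,2-dimethyl-1,3-benzodioxol-5-yl)ethenyl]-4-hydroxy-2H-pyran-2-one
Conditions: Bu4NF (1.5 equiv), THF, 0 °C → rt; then 1 M HCl to pH 2–3
Reagents that add atoms: none
Why: Fluoride attack at silicon triggers β-fragmentation with loss of ethene, the standard cleavage of 2-(trimethylsilyl)ethyl esters applied to the vinylogous ester, while acetonide and E-alkene are inert to fluoride.

**Step 5**
Reactants: 4 6-methyl-4-[2-(trimethylsilyl)ethoxy]-2H-pyran-2-one
Product: 10 2-oxo-4-[2-(trimethylsilyl)ethoxy]-2H-pyran-6-carbaldehyde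
Conditions: SeO2 (1.5 equiv), 1,4-dioxane, 150 °C (sealed tube)
Reagents that add atoms: selenium dioxide, O=[Se]=O
Why: Riley oxidation of the vinylogously activated 6-methyl group to the aldehyde is the known behaviour of 4-alkoxy-6-methyl-2-pyranones, and the silylethyl ether offers neither an acetal nor an oxidisable benzylic position.

**Step 6**
Reactants: 2 2,2-dimethyl-1,3-benzodioxole-5-carbaldehyde
Product: 11 (2,2-dimethyl-1,3-benzodioxol-5-yl)methanol
Conditions: NaBH4, MeOH, 0 °C
Reagents that add atoms: none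
Why: Borohydride reduction of the aryl aldehyde gives the benzylic alcohol and leaves the ketal untouched.

**Step 7**
Reactants: 12 (2R,5R)-hexane-2,5-diol
Product: 13 (2R,5R)-hexane-2,5-diyl dimethanesulfonate
Conditions: MsCl (2.4 equiv), Et3N (3 equiv), CH2Cl2, −20 → 0 °C
Reagents that add atoms: methanesulfonyl chloride, CS(=O)(=O)Cl
Why: O-Sulfonylation breaks no C–O bond, so both stereocentres are retained.

**Step 8**
Reactants: 13 (2R,5R)-hexane-2,5-diyl dimethanesulfonate
Product: 15 (2S,5S)-2,5-dimethylthiolane, via thiolate mesylate 14 (not isolated)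
Conditions: Na2S·9H2O (1.1 equiv), DMSO, rt
Reagents that add atoms: sodium sulfide (as nonahydrate), [Na+].[Na+].[S-2]
Why: Two successive SN2 displacements by sulfur (the second a 5-exo-tet closure) invert both carbinol centres, the established route to this C2-symmetric thiolane class, so the (2R,5R)-dimesylate gives the (2S,5S)-sulfide.

**Step 9**
Reactants: 11 (2,2-dimethyl-1,3-benzodioxol-5-yl)methanol, 15 (2S,5S)-2,5-dimethylthiolane
Product: 16 (2S,5S)-1-[(2,2-dimethyl-1,3-benzodioxol-5-yl)methyl]-2,5-dimethylthiolan-1-ium tetrafluoroborate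
Conditions: HBF4 (about 50% in Et2O, 1.0 equiv), 15 (1.5 equiv), CH2Cl2, 0 °C → rt; precipitation with Et2O
Reagents that add atoms: tetrafluoroboric acid, [H+].F[B-](F)(F)F
Why: Acid activation of the electron-rich benzylic alcohol and capture by the sulfide is a known preparation of benzylic sulfonium tetrafluoroborates; sulfur is no stereocentre because the thiolane is C2-symmetric, and the anhydrous acid leaves the acetonide intact.

**Step 10**
Reactants: 9 (E)-6-[2-(2,2-dimethyl-1,3-benzodioxol-5-yl)ethenyl]-4-hydroxy-2H-pyran-2-one, 10 2-oxo-4-[2-(trimethylsilyl)ethoxy]-2H-pyran-6-carbaldehyde, 16 (2S,5S)-1-[(2,2-dimethyl-1,3-benzodioxol-5-yl)methyl]-2,5-dimethylthiolan-1-ium tetrafluoroborate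
Product: 20 (2S,3S)-2-(2,2-dimethyl-1,3-benzodioxol-5-yl)-6-[(E)-2-(2,2-dimethyl-1,3-benzodioxol-5-yl)ethenyl]-3-{2-oxo-4-[2-(trimethylsilyl)ethoxy]-2H-pyran-6-yl}-2,3-dihydro-4H-furo[3,2-c]pyran-4-one, via alkylidene pyrandione 17 (not isolated), via sulfonium ylide 18 (not isolated), via sulfonium betaine 19 (not isolated)
Conditions: 9 (1.0 equiv), 10 (1.05 equiv), 16 (1.3 equiv), 4 Å MS, MeCN–CH2Cl2 (2:1), −20 °C; Cs2CO3 (2.0 equiv) in portions, −20 °C → rt
Reagents that add atoms: none
Why: Proposed new method: Cs2CO3 first ionises only the acidic hydroxypyranone 9, whose C3 condenses with the non-enolisable aldehyde 10 (Knoevenagel, C3a–C3) to the alkylidene pyrandione 17; the carbonate returned by that condensation then deprotonates salt 16, ylide 18 adds to the exocyclic carbon (C3–C2) to give betaine 19, and the enolate oxygen displaces the thiolane with inversion (C2–O1). The closest known reactions are the three-component couplings of 4-hydroxycoumarins and 4-hydroxy-2-pyranones with aldehydes and pyridinium ylides to trans-2,3-dihydrofuro[3,2-c] systems and the [4+1] annulations of sulfonium ylides with ortho-quinone methides; new here is a semi-stabilised, chiral benzylic thiolanium ylide on this acceptor. The dihydrofuran, the only ring formed, closes by 5-exo-tet O-alkylation through the C4 oxygen, as in the coumarin series. C2 is controlled by the C2-symmetric thiolane, whose methyl group syn to the ylide carbon shields one face while the aryl group points away from the ring, so that addition through the open face and inversion in the displacement give 2S; C3 is controlled by C2, because betaine formation is reversible and only the betaine that places pyranonyl and aryl trans closes quickly. The step must steer the ylide to 17 and away from aldehyde 10 (epoxide), and keep 17 from a second molecule of 9: the pKa gap between 9 and 16 holds back ylide formation until the condensation has run, 17 is by far the strongest electrophile present, and the bis-pyranone adduct is a reversible reservoir of 17 under base.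

**Step 11**
Reactants: 20 (2S,3S)-2-(2,2-dimethyl-1,3-benzodioxol-5-yl)-6-[(E)-2-(2,2-dimethyl-1,3-benzodioxol-5-yl)ethenyl]-3-{2-oxo-4-[2-(trimethylsilyl)ethoxy]-2H-pyran-6-yl}-2,3-dihydro-4H-furo[3,2-c]pyran-4-one
Product: 21 hypholomine B, (2S,3S)-2-(3,4-dihydroxyphenyl)-6-[(E)-2-(3,4-dihydroxyphenyl)ethenyl]-3-(4-hydroxy-2-oxo-2H-pyran-6-yl)-2,3-dihydro-4H-furo[3,2-c]pyran-4-one
Conditions: CF3CO2H–H2O (9:1), degassed, argon, 0 °C → rt; evaporation, reversed-phase chromatography
Reagents that add atoms: none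
Why: Aqueous trifluoroacetic acid hydrolyses both catechol isopropylidene ketals and cleaves the vinylogous 2-(trimethylsilyl)ethyl ester by acidolysis (ethene and a silyl species leave, no carbon electrophile is released); C3 is not epimerised by acid, and a reversible ionisation of C2–O1 would reclose to the more stable trans ring.

**Compound list**
1 | 3,4-dihydroxybenzaldehyde | O=Cc1ccc(O)c(O)c1 | starting material
2 | 2,2-dimethyl-1,3-benzodioxole-5-carbaldehyde | O=Cc1ccc2OC(C)(C)Oc2c1 | intermediate
3 | 4-hydroxy-6-methyl-2H-pyran-2-one (triacetic acid lactone) | Cc1cc(O)cc(=O)o1 | starting material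
4 | 6-methyl-4-[2-(trimethylsilyl)ethoxy]-2H-pyran-2-one | Cc1cc(OCC[Si](C)(C)C)cc(=O)o1 | intermediate
5 | lithium 6-methylidene-4-[2-(trimethylsilyl)ethoxy]-6H-pyran-2-olate (C7-lithiated 4, drawn as extended enolate) | [Li+].[O-]C1=CC(OCC[Si](C)(C)C)=CC(=C)O1 | intermediate
6 | lithium 1-(2,2-dimethyl-1,3-benzodioxol-5-yl)-2-{2-oxo-4-[2-(trimethylsilyl)ethoxy]-2H-pyran-6-yl}ethan-1-olate (racemic) | [Li+].[O-]C(Cc1cc(OCC[Si](C)(C)C)cc(=O)o1)c1ccc2OC(C)(C)Oc2c1 | intermediate
7 | 1-(2,2-dimethyl-1,3-benzodioxol-5-yl)-2-{2-oxo-4-[2-(trimethylsilyl)ethoxy]-2H-pyran-6-yl}ethyl methanesulfonate (racemic) | CS(=O)(=O)OC(Cc1cc(OCC[Si](C)(C)C)cc(=O)o1)c1ccc2OC(C)(C)Oc2c1 | intermediate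
8 | (E)-6-[2-(2,2-dimethyl-1,3-benzodioxol-5-yl)ethenyl]-4-[2-(trimethylsilyl)ethoxy]-2H-pyran-2-one | O=c1cc(OCC[Si](C)(C)C)cc(/C=C/c2ccc3OC(C)(C)Oc3c2)o1 | intermediate
9 | (E)-6-[2-(2,2-dimethyl-1,3-benzodioxol-5-yl)ethenyl]-4-hydroxy-2H-pyran-2-one | O=c1cc(O)cc(/C=C/c2ccc3OC(C)(C)Oc3c2)o1 | intermediate
10 | 2-oxo-4-[2-(trimethylsilyl)ethoxy]-2H-pyran-6-carbaldehyde | O=Cc1cc(OCC[Si](C)(C)C)cc(=O)o1 | intermediate
11 | (2,2-dimethyl-1,3-benzodioxol-5-yl)methanol | OCc1ccc2OC(C)(C)Oc2c1 | intermediate
12 | (2R,5R)-hexane-2,5-diol | C[C@@H](O)CC[C@@H](C)O | starting material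
13 | (2R,5R)-hexane-2,5-diyl dimethanesulfonate | C[C@@H](OS(C)(=O)=O)CC[C@@H](C)OS(C)(=O)=O | intermediate
14 | sodium (2S,5R)-5-[(methylsulfonyl)oxy]hexane-2-thiolate | [Na+].C[C@H]([S-])CC[C@@H](C)OS(C)(=O)=O | intermediate
15 | (2S,5S)-2,5-dimethylthiolane | C[C@H]1CC[C@H](C)S1 | intermediate
16 | (2S,5S)-1-[(2,2-dimethyl-1,3-benzodioxol-5-yl)methyl]-2,5-dimethylthiolan-1-ium tetrafluoroborate | C[C@H]1CC[C@H](C)[S+]1Cc1ccc2OC(C)(C)Oc2c1.F[B-](F)(F)F | intermediate
17 | 6-[(E)-2-(2,2-dimethyl-1,3-benzodioxol-5-yl)ethenyl]-3-({2-oxo-4-[2-(trimethylsilyl)ethoxy]-2H-pyran-6-yl}methylidene)-2H-pyran-2,4(3H)-dione (exocyclic alkene geometry not fixed) | O=C1OC(/C=C/c2ccc3OC(C)(C)Oc3c2)=CC(=O)C1=Cc1cc(OCC[Si](C)(C)C)cc(=O)o1 | intermediate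
18 | [(2S,5S)-2,5-dimethylthiolan-1-ium-1-yl](2,2-dimethyl-1,3-benzodioxol-5-yl)methanide | C[C@H]1CC[C@H](C)[S+]1[CH-]c1ccc2OC(C)(C)Oc2c1 | intermediate
19 | 3-[(1R,2R)-2-(2,2-dimethyl-1,3-benzodioxol-5-yl)-2-[(2S,5S)-2,5-dimethylthiolan-1-ium-1-yl]-1-{2-oxo-4-[2-(trimethylsilyl)ethoxy]-2H-pyran-6-yl}ethyl]-6-[(E)-2-(2,2-dimethyl-1,3-benzodioxol-5-yl)ethenyl]-2-oxo-2H-pyran-4-olate | [O-]C1=C(C(=O)OC(/C=C/c2ccc3OC(C)(C)Oc3c2)=C1)[C@H](c1cc(OCC[Si](C)(C)C)cc(=O)o1)[C@H](c1ccc2OC(C)(C)Oc2c1)[S+]1[C@@H](C)CC[C@@H]1C | intermediate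
20 | (2S,3S)-2-(2,2-dimethyl-1,3-benzodioxol-5-yl)-6-[(E)-2-(2,2-dimethyl-1,3-benzodioxol-5-yl)ethenyl]-3-{2-oxo-4-[2-(trimethylsilyl)ethoxy]-2H-pyran-6-yl}-2,3-dihydro-4H-furo[3,2-c]pyran-4-one | O=c1cc(OCC[Si](C)(C)C)cc([C@H]2c3c(cc(/C=C/c4ccc5OC(C)(C)Oc5c4)oc3=O)O[C@@H]2c2ccc3OC(C)(C)Oc3c2)o1 | intermediate
21 | hypholomine B | O=c1cc(O)cc([C@H]2c3c(cc(/C=C/c4ccc(O)c(O)c4)oc3=O)O[C@@H]2c2ccc(O)c(O)c2)o1 | target

**Totals**
Total step count: 11. Longest linear sequence: 5 steps (for example steps 2, 3, 4, 10, 11, or steps 7, 8, 9, 10, 11).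

**Steps most likely to fail**

Step 10 (proposed new method). The ylide may form while aldehyde 10 is still free and be lost to epoxide formation, or the salt may benzylate the pyranone enolate. The alkylidene pyrandione may also be drained by a second pyranone before the ylide arrives, and face selection by the thiolanium ylide on this acceptor or the trans closure may be poor. The fallback uses known chemistry, the oxidative radical annulation of a 4-hydroxy-2-pyranone onto a styrene. It sets out from 9, with alkene 8 (3 equiv) as partner, under Mn(OAc)3·2H2O (2.2 equiv) in AcOH at 60 °C. The C3 radical of 9, formed from its trivalent manganese enolate, should add to the styryl carbon next to the pyranone of 8. The benzylic radical is then oxidised to the cation and the 4-oxygen closes the ring. This should give the trans-dihydrofuran as the racemate, that is 20 together with the (2R,3R)-enantiomer of 20 F1. Preparative HPLC on a chiral stationary phase removes it and the route is rejoined at 20; aldehyde 10 and salt 16 are then not needed.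

Step 5. At the temperature the oxidation needs, the silylethyl ether may be cleaved by the selenous acid formed, or oxidation may run on to the carboxylic acid. The fallback sets out from 8, whose styryl alkene masks the same aldehyde. With OsO4 (cat.), NaIO4 and 2,6-lutidine in dioxane–H2O at rt, syn-dihydroxylation should give racemic 6-[2-(2,2-dimethyl-1,3-benzodioxol-5-yl)-1,2-dihydroxyethyl]-4-[2-(trimethylsilyl)ethoxy]-2H-pyran-2-one F2. Periodate cleavage in the same flask then gives aldehyde 10, where the route is rejoined, and returns aldehyde 2.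

Step 11. Slow acidolysis of the silylethyl ether may force long exposure to strong acid. During that time the benzylic C2–O1 bond may ionise (epimerisation at C2, capture by water) or the catechols may oxidise. The fallback unveils in two orthogonal stages. From 20, Bu4NF buffered with AcOH in THF removes the silylethyl ether by fluoride-induced fragmentation and should give (2S,3S)-2-(2,2-dimethyl-1,3-benzodioxol-5-yl)-6-[(E)-2-(2,2-dimethyl-1,3-benzodioxol-5-yl)ethenyl]-3-(4-hydroxy-2-oxo-2H-pyran-6-yl)-2,3-dihydro-4H-furo[3,2-c]pyran-4-one F3. The acetonides are then hydrolysed under weaker acid, AcOH–H2O (4:1) at 60 °C under argon, to reach 21.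

**Further compounds**
F1 | step 10 | (2R,3R)-2-(2,2-dimethyl-1,3-benzodioxol-5-yl)-6-[(E)-2-(2,2-dimethyl-1,3-benzodioxol-5-yl)ethenyl]-3-{2-oxo-4-[2-(trimethylsilyl)ethoxy]-2H-pyran-6-yl}-2,3-dihydro-4H-furo[3,2-c]pyran-4-one (enantiomer of 20) | O=c1cc(OCC[Si](C)(C)C)cc([C@@H]2c3c(cc(/C=C/c4ccc5OC(C)(C)Oc5c4)oc3=O)O[C@H]2c2ccc3OC(C)(C)Oc3c2)o1
F2 | step 5 | 6-[(1S*,2R*)-2-(2,2-dimethyl-1,3-benzodioxol-5-yl)-1,2-dihydroxyethyl]-4-[2-(trimethylsilyl)ethoxy]-2H-pyran-2-one (racemic, one enantiomer drawn) | O[C@H](c1cc(OCC[Si](C)(C)C)cc(=O)o1)[C@H](O)c1ccc2OC(C)(C)Oc2c1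
F3 | step 11 | (2S,3S)-2-(2,2-dimethyl-1,3-benzodioxol-5-yl)-6-[(E)-2-(2,2-dimethyl-1,3-benzodioxol-5-yl)ethenyl]-3-(4-hydroxy-2-oxo-2H-pyran-6-yl)-2,3-dihydro-4H-furo[3,2-c]pyran-4-one | O=c1cc(O)cc([C@H]2c3c(cc(/C=C/c4ccc5OC(C)(C)Oc5c4)oc3=O)O[C@@H]2c2ccc3OC(C)(C)Oc3c2)o1
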